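## The problem

The target (41) is a stilbene trimer with nine rings: a fused pentacyclic core built around a benzene ring X that has a single free position, and four pendant hydroxyphenyl rings. Going round ring X, Xa carries the oxygen of dihydrofuran 1, Xb is CH, Xc carries the oxygen of dihydrofuran 2, and Xd, Xe and Xf carry carbon. Furan 1 is O–Ca–Cb–Xf–Xa (Ca bears 4-hydroxyphenyl, Cb bears 3,5-dihydroxyphenyl), furan 2 is O–Ce–Cd–Xd–Xc (Ce bears 4-hydroxyphenyl), and the seven-membered ring is Xe–CH2–Cc–Y1–Y2–Cd–Xd, where Cc bears 2,4-dihydroxyphenyl and Y1–Y2 is one edge of resorcinol ring Y (Y3 and Y5 are CH, Y4 and Y6 carry OH, Y6 next to Y1). All five stereocentres Ca, Cb, Cc, Cd and Ce are R, and both furans are trans. Within a furan the trans arrangement is the stable one, so Cd can be set from Ce, but Ca/Cb are insulated from the other three by the flat ring X and Cc meets Cd only across the seven-membered ring, so three independent absolute inductions are needed (furan 1, Ce, Cc). The O–CH(4-oxyphenyl) bonds of both furans ionize in acid, which epimerizes Ca and Ce and lets any nearby oxygen or arene capture the cation; the electron-rich rings are sensitive to electrophiles and oxidants; and once Y2 of a Y1=Y2 cycloheptene carries a carbonyl group, Cc–H is vinylogously acidic, so base can move the double bond or scramble Cc. The enabling feature is ring Y: besides its two oxygens it has only two carbon substituents, and they are neighbours (Cc on Y1, Cd on Y2). Ring Y therefore maps onto a cycloheptene double bond (Y1=Y2), a diazoacetyl group on Y2 (its carbons become Y6 and Y3 after a Wolff shift) and ethoxyethyne (Y5 and Y4), and can be made last, under neutral conditions, with all five stereocentres in place.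

## Retrosynthesis

**41 from 40.** Only O-alkyl bonds are cut: six methyl ethers and the ethyl ether on Y4. Methyl ethers are used for every phenol outside ring X because they survive organolithiums, radicals, carbenes and metathesis, and BBr3 is the established reagent for freeing stilbene-oligomer phenols next to aryl-substituted dihydrofurans. The ethyl group left by the key step falls in the same operation. The forward step must not open the furans irreversibly.

**40 from 34 and 35.** Four C–C bonds of ring Y are cut (Y2–Y3, Y3–Y4, Y5–Y6, Y6–Y1), leading to diazoketone 34 and ethoxyethyne 35. The neighbouring cuts, a Friedel–Crafts closure of the seven-membered ring onto a preformed ring Y or a cross-coupling at Y1 or Y2, would create Cc or Cd in the ring-closing step or need acid. This cut removes a whole ring, no stereocentre and no regiochemical choice, since only Y1 carries the hydrogen that aromatization needs. It asks for a neutral ketene-forming step and for a double bond that has stayed between Y1 and Y2.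

**34 from 32, and 32 from 31.** The diazoacetyl group is cut at its C–C bond to acid 32 and diazomethane; the cycloheptene is cut at Y1=Y2 to diene acid 31 (ring-closing metathesis). An aldol or Horner-type closure would need an enolizable aldehyde on Cc and base, and an enol triflate from a Y2 ketone could form on the Cd side. Metathesis is neutral and places the double bond by construction. The acid is freed before ring closure, because afterwards Cc–H is γ to the carbonyl. The forward metathesis must accept a 2-substituted acrylic acid.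

**31 from 30, and 30 from 26.** The exocyclic methylene carbon is removed from the acrylate, leading to acetate 26. The detour is deliberate: an acrylate would not survive the organocopper step that builds the arm on Xe, while the saturated ester does, and it is the direct product of the reaction that closes furan 2.

**26 from 24 and 25; 24 from 23; 23 from 21 and 22; 21 from 20; 20 from 19.** The Cc–aryl bond is cut in an SN2′ sense: allylic phosphate 24 and arylboronate 25 give Cc and its vinyl group in one catalytic step. An auxiliary-based alkylation of a (2,4-dimethoxyphenyl)acetyl unit would reach the same centre but pass through a racemization-prone α-aryl aldehyde on the way to the vinyl group. The four-carbon chain of 24 comes from benzylic bromide 21 and stannane 22 (via 23), and 21 from silyl ether 19 through alcohol 20. The arm is built after furan 2 because its terminal alkene would capture the aryl radical of step 10 and compete in the cross-metathesis of step 9.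

**19 from 18; 18 from 16 and 17; 16 from 12 and 14.** Furan 2 is cut at Xd–Cd: aryl bromide 18 with a tethered enoate closes by 5-exo radical addition, and Ce, already in place, steers Cd to the trans side. The enoate is cut at its double bond to allyl ether 16 and methyl acrylate 17, and 16 at O–Ce to phenol 12 and carbonate 14 (from alcohol 13), an Ir-catalysed allylic etherification that sets Ce. A carbene C–H insertion from an aryldiazoacetate would give a C3 ester that needs homologation. Addition of a 2-(alkoxycarbonyl)allyl metal to 4-methoxybenzaldehyde ends in a lactone whose conversion to the furan is thermodynamically uncertain. The chosen order delivers the CH2CO2Me group that later steps need.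

**12 from 11; 11 from 9; 9 from 5 and 6.** Furan 1 is cut at Ca–Cb: a diaryl carbene on the carbon attached to Xf inserts into the O–CH2 bond of the neighbouring 4-methoxybenzyl ether (hydrazone 9, cis product 11). This is the proven substrate class for that reaction, and the protecting group supplies Ca and its aryl ring. Acid then removes the second 4-methoxybenzyl group and turns the cis ring into the trans ring (12). Hydrazone 9 is cut at the carbene carbon to dibromide 5 and nitrile 6. The silyl ether is bulky and acid-stable on purpose: a free CH2OH on Xe would trap the Ca cation as a six-membered ether.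

**5 from 4, 3, 1 and 2.** Dibromide 5 goes back through alcohol 4 and bis-ether 3 to 3,5-dihydroxybenzyl alcohol 1 and 4-methoxybenzyl chloride 2. Because 5 is symmetric, either bromine can be exchanged first, so Xd and Xf are differentiated without any regiochemical effort.

## Roads not taken

**Alternative 1:** The cut goes through both furans at once (Ca–Cb, O–Ca, Cd–Ce, O–Ce), with ring Y treated as the second of two identical 3,5-dimethoxyphenyl groups. Forward, the precursor of A1 would lose sulfinate twice from benzylic positions on Xd and Xf, and each ortho-quinone methide would take up a chiral 4-methoxybenzyl sulfonium ylide to give the C2-symmetric bis(dihydrofuran) A1.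
- Merits: four stereocentres and two rings in one operation, trans rings directly, no acid, and a double induction that raises the enantiomeric purity of the C2 product.
- Weak points: A1 still lacks the seven-membered ring. It must be closed by bonding Cc to an ortho position of one of the two equivalent aryl groups, which creates Cc late, under acid or metal catalysis, beside two ionizable furans and with only remote control from Cd. The arm on Xe must also be grown from a benzylic position flanked by two bulky furan carbons.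
- Comparison: up to the bis(dihydrofuran) stage this road is clearly shorter than the chosen one, which needs nine steps for the same rings (steps 1–6 and 8–10) and builds them by unrelated reactions. Against that, the chosen plan fixes Cc by a catalyst before the seven-membered ring exists, closes that ring by metathesis without forming a stereocentre, and makes ring Y regiospecifically.

**Alternative 2:** The cut removes the CH2–Xe and Xd–Cd bonds and leaves Cd=Ce as an exocyclic benzylidene. Forward, an iodide function on Xd of a ring X fragment holding furan 1 would be ortho-alkylated at Xe, through a palladium/norbornene relay, by the primary bromide of a fragment holding Cc, ring Y and a stilbene. The aryl–palladium species then returns to Xd, adds to the stilbene and loses β-hydride to give A2.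
- Merits: two fragments of similar size, two C–C bonds and the seven-membered ring in one step, ring Y bought with its oxygens in place, no diazo compound and no photochemistry.
- Weak points: the alkyl bromide is β-branched, a class that is slow in this ortho-alkylation and prone to elimination. The closing insertion is a 7-exo addition to a 1,2-diaryl alkene. A2 has neither Cd nor Ce; both must arise when the freed Xc phenol adds across the benzylidene, in acid, with Cd controlled only by Cc across the ring.
- Comparison: this road is more convergent and probably several steps shorter. The chosen plan sets against it that Cd and Ce are made before the seven-membered ring, each under its own control, and that no stereocentre is created on the finished skeleton.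

**Alternative 3:** The cut removes Xd–Cd and O–Ce and takes furan 2 to the benzofuran oxidation level. Forward, an ortho-iodophenol unit on ring X and an aryl alkyne on ring Y, joined through CH2–Cc, would undergo aryl-palladation of the alkyne and C–O reductive elimination, closing the seven-membered ring and the furan together (A3).
- Merits: the whole carbon skeleton with all oxygens from one acyclic precursor, a robust aromatic furan in place of an ionizable one for most of the route, and familiar palladium chemistry.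
- Weak points: the annulation must run in a medium-ring mode with a tether that strains the syn insertion. A3 must still be reduced to the trans-dihydrofuran, a reduction of a tetrasubstituted, ring-fused benzofuran that sets Cd and Ce at the very end with Cc as the only control and with furan 1 exposed to the same acid or catalyst.
- Comparison: in step count and in the security of the ring-forming step this road is at least as good as the chosen one. Its price is that two of five stereocentres are left to substrate control on the complete ring system, which the chosen plan avoids at the cost of a longer sequence and a photochemical step.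

Key step: step 20

Assumption: the catalyst enantiomers used in steps 5, 8 and 15 are those expected to give the drawn configurations (the mirror-image catalyst is used if the sense of induction proves opposite), and stannane 22 and boronate 25 are taken as purchased materials.

## Steps

Step 1
Reactants: 1 3,5-dihydroxybenzyl alcohol; 2 4-methoxybenzyl chloride
Product: 3 [3,5-bis(4-methoxybenzyloxy)phenyl]methanol
Conditions: 2 (2.1 equiv), K2CO3, Bu4NI (cat.), DMF, 50 °C
Reagents that add atoms: 4-methoxybenzyl chloride (2), COc1ccc(CCl)cc1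
Why: Williamson etherification; the two phenoxides are alkylated much faster than the neutral benzylic alcohol. One 4-methoxybenzyl group later supplies Ca and its aryl ring, the other is an acid-labile protection for the Xc oxygen.

Step 2
Reactants: 3 [3,5-bis(4-methoxybenzyloxy)phenyl]methanol
Product: 4 [2,6-dibromo-3,5-bis(4-methoxybenzyloxy)phenyl]methanol
Conditions: NBS (2.05 equiv), MeCN, 0 °C to rt
Reagents that add atoms: N-bromosuccinimide, O=C1CCC(=O)N1Br
Why: Electrophilic aromatic bromination; in 5-substituted resorcinol diethers the positions ortho to the CH2 group and para to an ether oxygen (Xd, Xf) react first, and the position between the two bulky ethers (Xb) is shielded.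

Step 3
Reactants: 4 [2,6-dibromo-3,5-bis(4-methoxybenzyloxy)phenyl]methanol
Product: 5 tert-butyl{[2,6-dibromo-3,5-bis(4-methoxybenzyloxy)phenyl]methoxy}diphenylsilane
Conditions: TBDPSCl, imidazole, DMF, rt
Reagents that add atoms: tert-butyl(chloro)diphenylsilane, CC(C)(C)[Si](Cl)(c1ccccc1)c1ccccc1
Why: Silylation of the primary alcohol; the tert-butyldiphenylsilyl ether is chosen because it survives butyllithium and trifluoroacetic acid and its oxygen is a poor nucleophile.

Step 4
Reactants: 5 dibromide silyl ether; 6 3,5-dimethoxybenzonitrile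
Product: 9 {3-bromo-2-[(tert-butyldiphenylsilyloxy)methyl]-4,6-bis(4-methoxybenzyloxy)phenyl}(3,5-dimethoxyphenyl)methanone hydrazone, via monolithiated arene 7 (not isolated), via diaryl ketimine 8 (not isolated)
Conditions: n-BuLi (1.05 equiv), THF, −78 °C; 6, −78 to −20 °C; MeOH; N2H4·H2O (10 equiv), EtOH, 80 °C
Reagents that add atoms: 3,5-dimethoxybenzonitrile (6), COc1cc(C#N)cc(OC)c1; hydrazine, NN
Why: Bromine–lithium exchange on the symmetric dibromide gives the same aryllithium whichever bromine reacts, and its addition to the nitrile gives an N–H ketimine. Transimination with hydrazine then forms the hydrazone by displacing ammonia, which avoids condensation at a doubly ortho-substituted ketone.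

Step 5
Reactants: 9 hydrazone
Product: 11 tert-butyl{[(2S,3R)-5-bromo-3-(3,5-dimethoxyphenyl)-6-(4-methoxybenzyloxy)-2-(4-methoxyphenyl)-2,3-dihydro-1-benzofuran-4-yl]methoxy}diphenylsilane (cis), via diaryldiazomethane 10 (not isolated)
Conditions: MnO2, CH2Cl2, 0 °C; filtration; Rh2(R-PTAD)4 (1 mol%), CH2Cl2, −20 °C to rt
Reagents that add atoms: none
Why: Oxidation of the hydrazone gives the diaryldiazomethane, and the donor/donor dirhodium carbene inserts into the adjacent ArO–CH2 bond (1,5 C–H insertion), forming Ca–Cb. This is the known enantioselective carbene C–H insertion route to cis-2,3-diaryl-dihydrobenzofurans; the chiral carboxylate ligands set Cb (R) and, with it, Ca (S).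

Step 6
Reactants: 11 cis-dihydrobenzofuran
Product: 12 (2R,3R)-5-bromo-4-[(tert-butyldiphenylsilyloxy)methyl]-3-(3,5-dimethoxyphenyl)-2-(4-methoxyphenyl)-2,3-dihydro-1-benzofuran-6-ol (trans)
Conditions: CF3CO2H/CH2Cl2 (1:4), 1,3,5-trimethoxybenzene (3 equiv), 0 °C to rt
Reagents that add atoms: none
Why: Acidolysis of the remaining 4-methoxybenzyl ether frees the Xc phenol, the benzyl cation being taken up by the scavenger. The same acid reversibly ionizes the O–Ca bond, and reclosure by the Xa oxygen gives the more stable trans ring while Cb is untouched. The silyl ether survives and is too poor a nucleophile to intercept the Ca cation, which a free hydroxymethyl group would do.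

Step 7
Reactants: 13 (E)-3-(4-methoxyphenyl)prop-2-en-1-ol
Product: 14 methyl (E)-3-(4-methoxyphenyl)prop-2-en-1-yl carbonate
Conditions: ClCO2Me, pyridine, CH2Cl2, 0 °C
Reagents that add atoms: methyl chloroformate, COC(=O)Cl
Why: Acylation of a primary allylic alcohol; the methyl carbonate is the standard leaving group for iridium-catalysed allylic substitution.

Step 8
Reactants: 12 trans phenol; 14 cinnamyl carbonate
Product: 16 (2R,3R)-5-bromo-4-[(tert-butyldiphenylsilyloxy)methyl]-3-(3,5-dimethoxyphenyl)-2-(4-methoxyphenyl)-6-{[(1R)-1-(4-methoxyphenyl)prop-2-en-1-yl]oxy}-2,3-dihydro-1-benzofuran, via lithium phenoxide 15 (not isolated)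
Conditions: LiN(SiMe3)2 (1.0 equiv), THF, 0 °C; 14, [Ir(cod)Cl]2 (2 mol%), (Ra,R,R)-binaphthol-derived N,N-bis(1-phenylethyl)phosphoramidite (4 mol%), THF, rt
Reagents that add atoms: methyl (E)-3-(4-methoxyphenyl)prop-2-en-1-yl carbonate (14), COC(=O)OC/C=C/c1ccc(OC)cc1
Why: Iridium-catalysed asymmetric allylic etherification of an aryloxide gives the branched ether, with the cyclometalated iridium–phosphoramidite complex controlling the face of the allyl terminus and so setting Ce (R). ortho-Halophenoxides are accepted nucleophiles, and the neutral conditions keep the ionizable benzylic ether intact.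

Step 9
Reactants: 16 allyl aryl ether; 17 methyl acrylate
Product: 18 methyl (2E,4R)-4-{[(2R,3R)-5-bromo-4-[(tert-butyldiphenylsilyloxy)methyl]-3-(3,5-dimethoxyphenyl)-2-(4-methoxyphenyl)-2,3-dihydro-1-benzofuran-6-yl]oxy}-4-(4-methoxyphenyl)but-2-enoate
Conditions: 17 (10 equiv), second-generation Hoveyda–Grubbs catalyst (H2IMes)Cl2Ru=CH(C6H4-2-OiPr) (5 mol%), CH2Cl2, 40 °C
Reagents that add atoms: methyl acrylate (17), C=CC(=O)OC
Why: Cross-metathesis of a terminal alkene with an acrylate is E-selective and driven by loss of ethene. The molecule has no other alkene at this stage.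

Step 10
Reactants: 18 bromo enoate
Product: 19 methyl 2-[(2R,3R,5R,6R)-4-[(tert-butyldiphenylsilyloxy)methyl]-3-(3,5-dimethoxyphenyl)-2,6-bis(4-methoxyphenyl)-2,3,5,6-tetrahydrobenzo[1,2-b:5,4-b']difuran-5-yl]acetate
Conditions: (Me3Si)3SiH (1.5 equiv), AIBN (0.2 equiv), toluene, 80 °C, slow addition
Reagents that add atoms: none
Why: The silyl radical abstracts bromine, the aryl radical adds 5-exo-trig to the β-carbon of the enoate (Xd–Cd bond), and the α-ester radical takes hydrogen from the silane. Cd is set by Ce: in the chair-like Beckwith transition state the Ce aryl group is pseudo-equatorial, which gives the 2,3-trans ring.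

Step 11
Reactants: 19 silyl ether
Product: 20 methyl 2-[(2R,3R,5R,6R)-3-(3,5-dimethoxyphenyl)-4-(hydroxymethyl)-2,6-bis(4-methoxyphenyl)-2,3,5,6-tetrahydrobenzo[1,2-b:5,4-b']difuran-5-yl]acetate
Conditions: Bu4NF, AcOH (1:1), THF, 0 °C to rt
Reagents that add atoms: none
Why: Fluoride-mediated desilylation; buffering with acetic acid keeps the liberated alkoxide from attacking the neighbouring methyl ester.

Step 12
Reactants: 20 benzylic alcohol
Product: 21 methyl 2-[(2R,3R,5R,6R)-4-(bromomethyl)-3-(3,5-dimethoxyphenyl)-2,6-bis(4-methoxyphenyl)-2,3,5,6-tetrahydrobenzo[1,2-b:5,4-b']difuran-5-yl]acetate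
Conditions: CBr4, PPh3, 2,6-lutidine, CH2Cl2, 0 °C
Reagents that add atoms: carbon tetrabromide, BrC(Br)(Br)Br
Why: Appel bromination of a primary benzylic alcohol under near-neutral conditions. The benzylic position is meta to both ring X oxygens, so it does not ionize.

Step 13
Reactants: 21 benzylic bromide; 22 (E)-3-(tributylstannyl)prop-2-en-1-ol
Product: 23 methyl 2-[(2R,3R,5R,6R)-3-(3,5-dimethoxyphenyl)-4-[(2E)-4-hydroxybut-2-en-1-yl]-2,6-bis(4-methoxyphenyl)-2,3,5,6-tetrahydrobenzo[1,2-b:5,4-b']difuran-5-yl]acetate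
Conditions: 22 (1.2 equiv), Pd2(dba)3 (2.5 mol%), AsPh3 (10 mol%), THF, 50 °C
Reagents that add atoms: (E)-3-(tributylstannyl)prop-2-en-1-ol (22), CCCC[Sn](CCCC)(CCCC)/C=C/CO
Why: Stille coupling of a benzylic bromide with an alkenylstannane proceeds with retention of alkene geometry. No aryl halide is left in the molecule to compete for zerovalent palladium.

Step 14
Reactants: 23 allylic alcohol
Product: 24 diethyl (2E)-4-[(2R,3R,5R,6R)-3-(3,5-dimethoxyphenyl)-5-(2-methoxy-2-oxoethyl)-2,6-bis(4-methoxyphenyl)-2,3,5,6-tetrahydrobenzo[1,2-b:5,4-b']difuran-4-yl]but-2-en-1-yl phosphate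
Conditions: ClP(O)(OEt)2, pyridine, DMAP (cat.), CH2Cl2, 0 °C
Reagents that add atoms: diethyl chlorophosphate, CCOP(=O)(Cl)OCC
Why: Phosphorylation of a primary allylic alcohol; the phosphate is the leaving group of choice for copper-catalysed SN2′ arylation.

Step 15
Reactants: 24 allylic phosphate; 25 2-(2,4-dimethoxyphenyl)-4,4,5,5-tetramethyl-1,3,2-dioxaborolane
Product: 26 methyl 2-[(2R,3R,5R,6R)-4-[(2S)-2-(2,4-dimethoxyphenyl)but-3-en-1-yl]-3-(3,5-dimethoxyphenyl)-2,6-bis(4-methoxyphenyl)-2,3,5,6-tetrahydrobenzo[1,2-b:5,4-b']difuran-5-yl]acetate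
Conditions: 25 (1.5 equiv), CuCl (5 mol%), chiral N-mesityl-N′-(2-hydroxyaryl)-4,5-diphenylimidazolinium chloride (6 mol%), NaOMe (2 equiv), THF, 30 °C
Reagents that add atoms: 2-(2,4-dimethoxyphenyl)-4,4,5,5-tetramethyl-1,3,2-dioxaborolane (25), COc1ccc(B2OC(C)(C)C(C)(C)O2)c(OC)c1
Why: Copper-catalysed enantioselective allyl–aryl coupling: the arylcopper–carbene complex formed from the boronate attacks the γ-carbon anti to the phosphate and gives the branched product with its vinyl group. The chiral N-heterocyclic carbene sets Cc (S here, the same spatial arrangement as R in the target). The methyl ester and both furans are inert to NaOMe and arylcopper at this temperature.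

Step 16
Reactants: 26 acetate
Product: 30 methyl 2-[(2R,3R,5S,6R)-4-[(2S)-2-(2,4-dimethoxyphenyl)but-3-en-1-yl]-3-(3,5-dimethoxyphenyl)-2,6-bis(4-methoxyphenyl)-2,3,5,6-tetrahydrobenzo[1,2-b:5,4-b']difuran-5-yl]prop-2-enoate, via lithium enolate 27 (not isolated), via Mannich base 28 (not isolated), via ammonium iodide 29 (not isolated)
Conditions: LiN(iPr)2, THF, −78 °C; CH2=NMe2+ I−, −78 °C to rt; MeI, MeOH; DBU, CH2Cl2, rt
Reagents that add atoms: dimethyl(methylidene)ammonium iodide (Eschenmoser's salt), C=[N+](C)C.[I-]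
Why: Standard α-methylenation of an ester: aminomethylation of the enolate, quaternization and E1cB loss of trimethylamine. The ester α-protons are far more acidic than the allylic Cc–H, so the arm is untouched; the change of the Cd descriptor from R to S reflects CIP priorities only.

Step 17
Reactants: 30 acrylate
Product: 31 2-[(2R,3R,5S,6R)-4-[(2S)-2-(2,4-dimethoxyphenyl)but-3-en-1-yl]-3-(3,5-dimethoxyphenyl)-2,6-bis(4-methoxyphenyl)-2,3,5,6-tetrahydrobenzo[1,2-b:5,4-b']difuran-5-yl]prop-2-enoic acid
Conditions: LiOH·H2O, THF/H2O (3:1), 40 °C; cold 1 M HCl to pH 4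
Reagents that add atoms: lithium hydroxide (its oxygen becomes the carboxyl OH), [Li+].[OH-]
Why: Saponification is done on the cross-conjugated acrylate, where neither Cc–H nor Cd–H is vinylogously acidic. After ring closure the same base would meet a γ-acidic Cc–H.

Step 18
Reactants: 31 diene acid
Product: 32 cycloheptene carboxylic acid: ring X with both trans-furans and the ring Xe–CH2–Cc(2,4-dimethoxyphenyl)–CH=C(CO2H)–Cd–Xd (Ca R, Cb R, Cc S, Cd S, Ce R)
Conditions: second-generation Grubbs catalyst (H2IMes)(PCy3)Cl2Ru=CHPh (10 mol%), 1,4-benzoquinone (20 mol%), toluene (2 mM), 80 °C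
Reagents that add atoms: none
Why: Ring-closing metathesis between the monosubstituted vinyl group and the 2-substituted acrylic acid closes the seven-membered ring with loss of ethene, and the double bond can only lie between Y1 and Y2. No stereocentre is formed; benzoquinone suppresses ruthenium hydride alkene migration.

Step 19
Reactants: 32 cycloheptene carboxylic acid
Product: 34 cycloheptene diazoketone: as 32 with C(=O)CH=N2 on Y2 (Ca R, Cb R, Cc S, Cd S, Ce R), via acid chloride 33 (not isolated)
Conditions: Me2C=C(Cl)NMe2, CH2Cl2, 0 °C to rt; CH2N2 (excess), Et2O, 0 °C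
Reagents that add atoms: diazomethane, C=[N+]=[N-]
Why: The chloroenamine makes the acid chloride without HCl or amine base, and acylation of diazomethane (first stage of the Arndt–Eistert sequence) gives the diazoketone, a second equivalent taking up HCl. The trisubstituted, hindered alkene resists dipolar addition and no base is present to deprotonate Cc–H.

Step 20
Reactants: 34 cycloheptene diazoketone; 35 ethoxyethyne
Product: 40 all-R Y4-O-ethyl hexa-O-methyl ether of the target bearing free OH on Y6, via vinylketene 36 (not isolated), via ethoxycyclobutenone 37 (not isolated), via dienylketene 38 (not isolated), via cyclohexadienone 39 (not isolated)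
Conditions: 35 (8 equiv), ClCH2CH2Cl (degassed), hν 365 nm, rt; then 80 °C
Reagents that add atoms: ethoxyethyne (35), CCOC#C
Why: Light expels N2 from the diazoketone and the cycloheptenyl carbon Y2 migrates (Wolff rearrangement) to give vinylketene 36. The nucleophilic CH terminus of ethoxyethyne bonds to the ketene carbonyl carbon and the [2+2] addition gives 4-alkenyl-3-ethoxycyclobutenone 37. On warming, reversible 4π ring opening gives dienylketene 38, whose E isomer closes ring Y by 6π electrocyclization between the ketene carbon and Y1 (cyclohexadienone 39), and tautomerization gives phenol 40. The closest known reaction is the photochemical-Wolff form of the vinylketene–alkyne benzannulation of α,β-unsaturated diazoketones with alkoxy- and siloxyalkynes, which gives resorcinol derivatives. No stereocentre is formed, and Cc and Cd, which flank the reacting alkene, survive because the medium contains neither acid nor base. The selectivity needed is regiochemical (OH next to the Cc-bearing carbon, OEt meta to it); it is secured by the polarity of the ynol ether and by the fact that only Y1 carries the hydrogen needed for aromatization. Irradiation at 365 nm addresses the diazoketone and not the alkoxyarene chromophores.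

Step 21
Reactants: 40 ring Y phenol ethyl ether
Product: 41 target compound CNP0154047.1
Conditions: BBr3 (14 equiv), CH2Cl2, −78 to 20 °C; MeOH; H2O
Reagents that add atoms: none
Why: Lewis-acid dealkylation of the ethyl ether and the six methyl ethers, the standard last step for permethylated stilbene oligomers. Any ionization of the furan O–CH bonds is reversible and recloses to the trans rings, which are the stable ones.

## Compound list

1 | 3,5-dihydroxybenzyl alcohol | OCc1cc(O)cc(O)c1 | starting material
2 | 4-methoxybenzyl chloride | COc1ccc(CCl)cc1 | starting material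
3 | [3,5-bis(4-methoxybenzyloxy)phenyl]methanol | OCc1cc(OCc2ccc(OC)cc2)cc(OCc2ccc(OC)cc2)c1 | intermediate
4 | [2,6-dibromo-3,5-bis(4-methoxybenzyloxy)phenyl]methanol | OCc1c(Br)c(OCc2ccc(OC)cc2)cc(OCc2ccc(OC)cc2)c1Br | intermediate
5 | tert-butyl{[2,6-dibromo-3,5-bis(4-methoxybenzyloxy)phenyl]methoxy}diphenylsilane | CC(C)(C)[Si](OCc1c(Br)c(OCc2ccc(OC)cc2)cc(OCc2ccc(OC)cc2)c1Br)(c1ccccc1)c1ccccc1 | intermediate
6 | 3,5-dimethoxybenzonitrile | COc1cc(C#N)cc(OC)c1 | starting material
7 | {3-bromo-2-[(tert-butyldiphenylsilyloxy)methyl]-4,6-bis(4-methoxybenzyloxy)phenyl}lithium | CC(C)(C)[Si](OCc1c(Br)c(OCc2ccc(OC)cc2)cc(OCc2ccc(OC)cc2)c1[Li])(c1ccccc1)c1ccccc1 | intermediate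
8 | 1-{3-bromo-2-[(tert-butyldiphenylsilyloxy)methyl]-4,6-bis(4-methoxybenzyloxy)phenyl}-1-(3,5-dimethoxyphenyl)methanimine | CC(C)(C)[Si](OCc1c(Br)c(OCc2ccc(OC)cc2)cc(OCc2ccc(OC)cc2)c1C(=N)c1cc(OC)cc(OC)c1)(c1ccccc1)c1ccccc1 | intermediate
9 | {3-bromo-2-[(tert-butyldiphenylsilyloxy)methyl]-4,6-bis(4-methoxybenzyloxy)phenyl}(3,5-dimethoxyphenyl)methanone hydrazone | CC(C)(C)[Si](OCc1c(Br)c(OCc2ccc(OC)cc2)cc(OCc2ccc(OC)cc2)c1C(=NN)c1cc(OC)cc(OC)c1)(c1ccccc1)c1ccccc1 | intermediate
10 | 3-bromo-2-[(tert-butyldiphenylsilyloxy)methyl]-1-[diazo(3,5-dimethoxyphenyl)methyl]-4,6-bis(4-methoxybenzyloxy)benzene | CC(C)(C)[Si](OCc1c(Br)c(OCc2ccc(OC)cc2)cc(OCc2ccc(OC)cc2)c1C(=[N+]=[N-])c1cc(OC)cc(OC)c1)(c1ccccc1)c1ccccc1 | intermediate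
11 | tert-butyl{[(2S,3R)-5-bromo-3-(3,5-dimethoxyphenyl)-6-(4-methoxybenzyloxy)-2-(4-methoxyphenyl)-2,3-dihydro-1-benzofuran-4-yl]methoxy}diphenylsilane (cis) | COc1ccc([C@H]2Oc3cc(OCc4ccc(OC)cc4)c(Br)c(CO[Si](c4ccccc4)(c4ccccc4)C(C)(C)C)c3[C@H]2c2cc(OC)cc(OC)c2)cc1 | intermediate
12 | (2R,3R)-5-bromo-4-[(tert-butyldiphenylsilyloxy)methyl]-3-(3,5-dimethoxyphenyl)-2-(4-methoxyphenyl)-2,3-dihydro-1-benzofuran-6-ol (trans) | COc1ccc([C@@H]2Oc3cc(O)c(Br)c(CO[Si](c4ccccc4)(c4ccccc4)C(C)(C)C)c3[C@H]2c2cc(OC)cc(OC)c2)cc1 | intermediate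
13 | (E)-3-(4-methoxyphenyl)prop-2-en-1-ol | COc1ccc(/C=C/CO)cc1 | starting material
14 | methyl (E)-3-(4-methoxyphenyl)prop-2-en-1-yl carbonate | COC(=O)OC/C=C/c1ccc(OC)cc1 | intermediate
15 | lithium (2R,3R)-5-bromo-4-[(tert-butyldiphenylsilyloxy)methyl]-3-(3,5-dimethoxyphenyl)-2-(4-methoxyphenyl)-2,3-dihydro-1-benzofuran-6-olate | COc1ccc([C@@H]2Oc3cc([O-])c(Br)c(CO[Si](c4ccccc4)(c4ccccc4)C(C)(C)C)c3[C@H]2c2cc(OC)cc(OC)c2)cc1.[Li+] | intermediate
16 | (2R,3R)-5-bromo-4-[(tert-butyldiphenylsilyloxy)methyl]-3-(3,5-dimethoxyphenyl)-2-(4-methoxyphenyl)-6-{[(1R)-1-(4-methoxyphenyl)prop-2-en-1-yl]oxy}-2,3-dihydro-1-benzofuran | COc1ccc([C@@H]2Oc3cc(O[C@H](C=C)c4ccc(OC)cc4)c(Br)c(CO[Si](c4ccccc4)(c4ccccc4)C(C)(C)C)c3[C@H]2c2cc(OC)cc(OC)c2)cc1 | intermediate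
17 | methyl acrylate | C=CC(=O)OC | starting material
18 | methyl (2E,4R)-4-{[(2R,3R)-5-bromo-4-[(tert-butyldiphenylsilyloxy)methyl]-3-(3,5-dimethoxyphenyl)-2-(4-methoxyphenyl)-2,3-dihydro-1-benzofuran-6-yl]oxy}-4-(4-methoxyphenyl)but-2-enoate | COc1ccc([C@@H]2Oc3cc(O[C@H](/C=C/C(=O)OC)c4ccc(OC)cc4)c(Br)c(CO[Si](c4ccccc4)(c4ccccc4)C(C)(C)C)c3[C@H]2c2cc(OC)cc(OC)c2)cc1 | intermediate
19 | methyl 2-[(2R,3R,5R,6R)-4-[(tert-butyldiphenylsilyloxy)methyl]-3-(3,5-dimethoxyphenyl)-2,6-bis(4-methoxyphenyl)-2,3,5,6-tetrahydrobenzo[1,2-b:5,4-b']difuran-5-yl]acetate | COc1ccc([C@@H]2Oc3cc4c(c(CO[Si](c5ccccc5)(c5ccccc5)C(C)(C)C)c3[C@H]2c2cc(OC)cc(OC)c2)[C@@H](CC(=O)OC)[C@H](c2ccc(OC)cc2)O4)cc1 | intermediate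
20 | methyl 2-[(2R,3R,5R,6R)-3-(3,5-dimethoxyphenyl)-4-(hydroxymethyl)-2,6-bis(4-methoxyphenyl)-2,3,5,6-tetrahydrobenzo[1,2-b:5,4-b']difuran-5-yl]acetate | COc1ccc([C@@H]2Oc3cc4c(c(CO)c3[C@H]2c2cc(OC)cc(OC)c2)[C@@H](CC(=O)OC)[C@H](c2ccc(OC)cc2)O4)cc1 | intermediate
21 | methyl 2-[(2R,3R,5R,6R)-4-(bromomethyl)-3-(3,5-dimethoxyphenyl)-2,6-bis(4-methoxyphenyl)-2,3,5,6-tetrahydrobenzo[1,2-b:5,4-b']difuran-5-yl]acetate | COc1ccc([C@@H]2Oc3cc4c(c(CBr)c3[C@H]2c2cc(OC)cc(OC)c2)[C@@H](CC(=O)OC)[C@H](c2ccc(OC)cc2)O4)cc1 | intermediate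
22 | (E)-3-(tributylstannyl)prop-2-en-1-ol | CCCC[Sn](CCCC)(CCCC)/C=C/CO | starting material
23 | methyl 2-[(2R,3R,5R,6R)-3-(3,5-dimethoxyphenyl)-4-[(2E)-4-hydroxybut-2-en-1-yl]-2,6-bis(4-methoxyphenyl)-2,3,5,6-tetrahydrobenzo[1,2-b:5,4-b']difuran-5-yl]acetate | COc1ccc([C@@H]2Oc3cc4c(c(C/C=C/CO)c3[C@H]2c2cc(OC)cc(OC)c2)[C@@H](CC(=O)OC)[C@H](c2ccc(OC)cc2)O4)cc1 | intermediate
24 | diethyl (2E)-4-[(2R,3R,5R,6R)-3-(3,5-dimethoxyphenyl)-5-(2-methoxy-2-oxoethyl)-2,6-bis(4-methoxyphenyl)-2,3,5,6-tetrahydrobenzo[1,2-b:5,4-b']difuran-4-yl]but-2-en-1-yl phosphate | COc1ccc([C@@H]2Oc3cc4c(c(C/C=C/COP(=O)(OCC)OCC)c3[C@H]2c2cc(OC)cc(OC)c2)[C@@H](CC(=O)OC)[C@H](c2ccc(OC)cc2)O4)cc1 | intermediate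
25 | 2-(2,4-dimethoxyphenyl)-4,4,5,5-tetramethyl-1,3,2-dioxaborolane | COc1ccc(B2OC(C)(C)C(C)(C)O2)c(OC)c1 | starting material
26 | methyl 2-[(2R,3R,5R,6R)-4-[(2S)-2-(2,4-dimethoxyphenyl)but-3-en-1-yl]-3-(3,5-dimethoxyphenyl)-2,6-bis(4-methoxyphenyl)-2,3,5,6-tetrahydrobenzo[1,2-b:5,4-b']difuran-5-yl]acetate | COc1ccc([C@@H]2Oc3cc4c(c(C[C@H](c5ccc(OC)cc5OC)C=C)c3[C@H]2c2cc(OC)cc(OC)c2)[C@@H](CC(=O)OC)[C@H](c2ccc(OC)cc2)O4)cc1 | intermediate
27 | lithium enolate of 26 (ester enolate on the CH2CO2Me group, enolate geometry open, other centres as in 26) | COc1ccc([C@@H]2Oc3cc4c(c(C[C@H](c5ccc(OC)cc5OC)C=C)c3[C@H]2c2cc(OC)cc(OC)c2)[C@@H](C=C(O[Li])OC)[C@H](c2ccc(OC)cc2)O4)cc1 | intermediate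
28 | Mannich base: methyl 3-(dimethylamino)-2-[furan-2 C5 of 26]propanoate (new α-centre as a mixture, other centres as in 26) | COc1ccc([C@@H]2Oc3cc4c(c(C[C@H](c5ccc(OC)cc5OC)C=C)c3[C@H]2c2cc(OC)cc(OC)c2)[C@@H](C(CN(C)C)C(=O)OC)[C@H](c2ccc(OC)cc2)O4)cc1 | intermediate
29 | trimethylammonium iodide of 28 | COc1ccc([C@@H]2Oc3cc4c(c(C[C@H](c5ccc(OC)cc5OC)C=C)c3[C@H]2c2cc(OC)cc(OC)c2)[C@@H](C(C[N+](C)(C)C)C(=O)OC)[C@H](c2ccc(OC)cc2)O4)cc1.[I-] | intermediate
30 | methyl 2-[(2R,3R,5S,6R)-4-[(2S)-2-(2,4-dimethoxyphenyl)but-3-en-1-yl]-3-(3,5-dimethoxyphenyl)-2,6-bis(4-methoxyphenyl)-2,3,5,6-tetrahydrobenzo[1,2-b:5,4-b']difuran-5-yl]prop-2-enoate | COc1ccc([C@@H]2Oc3cc4c(c(C[C@H](c5ccc(OC)cc5OC)C=C)c3[C@H]2c2cc(OC)cc(OC)c2)[C@@H](C(=C)C(=O)OC)[C@H](c2ccc(OC)cc2)O4)cc1 | intermediate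
31 | 2-[(2R,3R,5S,6R)-4-[(2S)-2-(2,4-dimethoxyphenyl)but-3-en-1-yl]-3-(3,5-dimethoxyphenyl)-2,6-bis(4-methoxyphenyl)-2,3,5,6-tetrahydrobenzo[1,2-b:5,4-b']difuran-5-yl]prop-2-enoic acid | COc1ccc([C@@H]2Oc3cc4c(c(C[C@H](c5ccc(OC)cc5OC)C=C)c3[C@H]2c2cc(OC)cc(OC)c2)[C@@H](C(=C)C(=O)O)[C@H](c2ccc(OC)cc2)O4)cc1 | intermediate
32 | cycloheptene carboxylic acid: ring X with trans-furan 1, trans-furan 2 and the ring Xe–CH2–Cc(2,4-dimethoxyphenyl)–CH=C(CO2H)–Cd–Xd (Ca R, Cb R, Cc S, Cd S, Ce R) | COc1ccc([C@@H]2Oc3cc4c5c(c3[C@H]2c2cc(OC)cc(OC)c2)C[C@H](c2ccc(OC)cc2OC)C=C(C(=O)O)[C@H]5[C@H](c2ccc(OC)cc2)O4)cc1 | intermediate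
33 | acid chloride of 32 (stereocentres as in 32) | COc1ccc([C@@H]2Oc3cc4c5c(c3[C@H]2c2cc(OC)cc(OC)c2)C[C@H](c2ccc(OC)cc2OC)C=C(C(=O)Cl)[C@H]5[C@H](c2ccc(OC)cc2)O4)cc1 | intermediate
34 | cycloheptene diazoketone: as 32 with C(=O)CH=N2 on Y2 (Ca R, Cb R, Cc S, Cd S, Ce R) | COc1ccc([C@@H]2Oc3cc4c5c(c3[C@H]2c2cc(OC)cc(OC)c2)C[C@H](c2ccc(OC)cc2OC)C=C(C(=O)C=[N+]=[N-])[C@H]5[C@H](c2ccc(OC)cc2)O4)cc1 | intermediate
35 | ethoxyethyne | CCOC#C | starting material
36 | vinylketene: as 34 with CH=C=O on Y2 (spatial arrangement of all centres as in 34) | COc1ccc([C@@H]2Oc3cc4c5c(c3[C@H]2c2cc(OC)cc(OC)c2)C[C@H](c2ccc(OC)cc2OC)C=C(C=C=O)[C@H]5[C@H](c2ccc(OC)cc2)O4)cc1 | intermediate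
37 | 4-(cycloheptenyl)-3-ethoxycyclobut-2-en-1-one: Y2 bonded to the sp3 carbon of the cyclobutenone (that carbon as a mixture of epimers, other centres as in 34) | COc1ccc([C@@H]2Oc3cc4c5c(c3[C@H]2c2cc(OC)cc(OC)c2)C[C@H](c2ccc(OC)cc2OC)C=C(C6C(=O)C=C6OCC)[C@H]5[C@H](c2ccc(OC)cc2)O4)cc1 | intermediate
38 | dienylketene: Y2–CH=C(OEt)–CH=C=O with Y2 and the ketenyl group cis (other centres as in 34) | COc1ccc([C@@H]2Oc3cc4c5c(c3[C@H]2c2cc(OC)cc(OC)c2)C[C@H](c2ccc(OC)cc2OC)C=C(/C=C(\C=C=O)OCC)[C@H]5[C@H](c2ccc(OC)cc2)O4)cc1 | intermediate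
39 | cyclohexa-2,4-dienone: ring Y closed, Y1 still sp3 (CH, mixture of epimers), C=O at Y6, OEt at Y4 (other centres as in 34) | COc1ccc([C@@H]2Oc3cc4c5c(c3[C@H]2c2cc(OC)cc(OC)c2)C[C@H](c2ccc(OC)cc2OC)C6C(=O)C=C(OCC)C=C6[C@H]5[C@H](c2ccc(OC)cc2)O4)cc1 | intermediate
40 | Y4-O-ethyl hexa-O-methyl ether of the target bearing free OH on Y6: ring Y formed, six methyl ethers on the other oxygens (Ca, Cb, Cc, Cd, Ce all R) | COc1ccc([C@@H]2Oc3cc4c5c(c3[C@H]2c2cc(OC)cc(OC)c2)C[C@H](c2ccc(OC)cc2OC)c2c(O)cc(OCC)cc2[C@H]5[C@H](c2ccc(OC)cc2)O4)cc1 | intermediate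
41 | CNP0154047.1, the octaphenol (Ca, Cb, Cc, Cd, Ce all R) | Oc1ccc([C@@H]2Oc3cc4c5c(c3[C@H]2c2cc(O)cc(O)c2)C[C@H](c2ccc(O)cc2O)c2c(O)cc(O)cc2[C@H]5[C@H](c2ccc(O)cc2)O4)cc1 | target

## Step count and least certain steps

Total step count: 21. Longest linear sequence: 20 steps (steps 1–6 and 8–21, from 1 to 41); step 7 is a one-step side branch.

**Step 20 (key step).** The ketene may not be intercepted by the alkyne fast enough, so that it dimerizes or is taken by traces of water. The alkoxyarenes and aryl-substituted furans may absorb part of the light and suffer O–CH cleavage. The wrong rotamer of the diazoketone may give carbene insertion instead of the Wolff shift. Fallback, from 34 back to the route at 40: the rearrangement and the cycloaddition are separated and light is left out of the ring-forming stage. Silver benzoate (PhCO2Ag) with Et3N in aqueous THF converts 34 into the homologous β,γ-unsaturated acid F1 (Arndt–Eistert). Me2C=C(Cl)NMe2 gives its acid chloride F2. Slow addition of Et3N to F2 in the presence of 35 generates vinylketene 36 by dehydrochlorination in the dark; 36 is captured by 35 as cyclobutenone 37, and heating leads on through 38 and 39 to 40.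

**Step 4.** Exchange of hydrazine at the doubly ortho-substituted ketimine may be slow, so that hydrolysis to the ketone or azine formation takes over. Fallback, from 8 back to 9: ketimine 8 is used as its N-lithio salt (the addition product before the methanol quench) and is aminated on nitrogen with O-(diphenylphosphinyl)hydroxylamine, Ph2P(O)ONH2, which makes the N–N bond without any addition to the shielded carbon.

**Step 6.** The Ca cation may be captured by something other than the Xa oxygen (the silyl ether oxygen after partial desilylation, or the scavenger), epimerization may stop short, or the 4-methoxybenzyl cation may alkylate the electron-rich rings. Fallback, from 11 back to 12: the silyl ether is exchanged for a group whose oxygen cannot take part. Bu4NF gives the cis alcohol F3 and Ac2O/pyridine the cis acetate F4. The same acid treatment then gives the trans phenol acetate F5, K2CO3 in MeOH the trans diol F6, and silylation of the primary alcohol (TBDPSCl, 1 equiv, imidazole) returns 12.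

**Step 10.** Face selectivity at Cd may be poor, and the aryl radical may be reduced before it cyclizes. Fallback, from 18 back to 19: a polar ring closure replaces the radical one. Bromine–lithium exchange with t-BuLi at −100 °C is followed by intramolecular conjugate addition of the aryllithium to the enoate, with lithium held by the ether oxygen in a chair-like array that places the Ce aryl group equatorial; protonation of the enolate gives 19.

**Step 18.** The 2-substituted, electron-poor acrylic acid next to the crowded Cd may fail to enter the catalytic cycle, so that the vinyl group on Cc dimerizes or migrates. Fallback, from 30 back to 32: iBu2AlH reduces ester 30 to the allylic alcohol F7, whose more electron-rich 1,1-disubstituted alkene closes more readily to the cycloheptenyl carbinol F8. MnO2 gives the enal F9, and NaClO2/NaH2PO4/2-methylbut-2-ene gives 32.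

**Step 19.** Diazomethane may add as a dipole to the conjugated alkene, or the acid chloride may lose HCl through Cc–H to a ketene. Fallback, from 32 back to 34: carbonyldiimidazole and MeNHOMe·HCl give the Weinreb amide F10, and MeMgBr gives the methyl ketone F11. Kinetic deprotonation at the methyl group with LiN(SiMe3)2 at −78 °C, trifluoroacetylation with CF3CO2CH2CF3 and detrifluoroacetylative diazo transfer with MsN3/Et3N then give 34.

## Further compounds

F1 | step 20 | homologous acid: as 32 with CH2CO2H on Y2 | COc1ccc([C@@H]2Oc3cc4c5c(c3[C@H]2c2cc(OC)cc(OC)c2)C[C@H](c2ccc(OC)cc2OC)C=C(CC(=O)O)[C@H]5[C@H](c2ccc(OC)cc2)O4)cc1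
F2 | step 20 | acid chloride of F1 | COc1ccc([C@@H]2Oc3cc4c5c(c3[C@H]2c2cc(OC)cc(OC)c2)C[C@H](c2ccc(OC)cc2OC)C=C(CC(=O)Cl)[C@H]5[C@H](c2ccc(OC)cc2)O4)cc1
F0 | step 4 | none | none
F3 | step 6 | [(2S,3R)-5-bromo-3-(3,5-dimethoxyphenyl)-6-(4-methoxybenzyloxy)-2-(4-methoxyphenyl)-2,3-dihydro-1-benzofuran-4-yl]methanol (cis) | COc1ccc([C@H]2Oc3cc(OCc4ccc(OC)cc4)c(Br)c(CO)c3[C@H]2c2cc(OC)cc(OC)c2)cc1
F4 | step 6 | acetate of F3 (cis) | COc1ccc([C@H]2Oc3cc(OCc4ccc(OC)cc4)c(Br)c(COC(C)=O)c3[C@H]2c2cc(OC)cc(OC)c2)cc1
F5 | step 6 | [(2R,3R)-5-bromo-3-(3,5-dimethoxyphenyl)-6-hydroxy-2-(4-methoxyphenyl)-2,3-dihydro-1-benzofuran-4-yl]methyl acetate (trans) | COc1ccc([C@@H]2Oc3cc(O)c(Br)c(COC(C)=O)c3[C@H]2c2cc(OC)cc(OC)c2)cc1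
F6 | step 6 | (2R,3R)-5-bromo-3-(3,5-dimethoxyphenyl)-4-(hydroxymethyl)-2-(4-methoxyphenyl)-2,3-dihydro-1-benzofuran-6-ol (trans) | COc1ccc([C@@H]2Oc3cc(O)c(Br)c(CO)c3[C@H]2c2cc(OC)cc(OC)c2)cc1
F0 | step 10 | none | none
F7 | step 18 | allylic alcohol: as 30 with C(=CH2)CH2OH on Cd | COc1ccc([C@@H]2Oc3cc4c(c(C[C@H](c5ccc(OC)cc5OC)C=C)c3[C@H]2c2cc(OC)cc(OC)c2)[C@@H](C(=C)CO)[C@H](c2ccc(OC)cc2)O4)cc1
F8 | step 18 | cycloheptenyl carbinol: as 32 with CH2OH on Y2 | COc1ccc([C@@H]2Oc3cc4c5c(c3[C@H]2c2cc(OC)cc(OC)c2)C[C@H](c2ccc(OC)cc2OC)C=C(CO)[C@H]5[C@H](c2ccc(OC)cc2)O4)cc1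
F9 | step 18 | enal: as 32 with CHO on Y2 | COc1ccc([C@@H]2Oc3cc4c5c(c3[C@H]2c2cc(OC)cc(OC)c2)C[C@H](c2ccc(OC)cc2OC)C=C(C=O)[C@H]5[C@H](c2ccc(OC)cc2)O4)cc1
F10 | step 19 | N-methoxy-N-methylamide of 32 | COc1ccc([C@@H]2Oc3cc4c5c(c3[C@H]2c2cc(OC)cc(OC)c2)C[C@H](c2ccc(OC)cc2OC)C=C(C(=O)N(C)OC)[C@H]5[C@H](c2ccc(OC)cc2)O4)cc1
F11 | step 19 | methyl ketone: as 32 with C(=O)CH3 on Y2 | COc1ccc([C@@H]2Oc3cc4c5c(c3[C@H]2c2cc(OC)cc(OC)c2)C[C@H](c2ccc(OC)cc2OC)C=C(C(C)=O)[C@H]5[C@H](c2ccc(OC)cc2)O4)cc1
A1 | alternative 1 | C2-symmetric bis(trans-2,3-diaryl-dihydrofuran) of ring X with a triisopropylsilyloxymethyl group on Xe | COc1ccc([C@@H]2Oc3cc4c(c(CO[Si](C(C)C)(C(C)C)C(C)C)c3[C@H]2c2cc(OC)cc(OC)c2)[C@@H](c2cc(OC)cc(OC)c2)[C@H](c2ccc(OC)cc2)O4)cc1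
A2 | alternative 2 | 5-(4-methoxybenzylidene)dibenzosuberane carrying furan 1 and a methoxymethyl ether on Xc | COc1ccc([C@@H]2Oc3cc(OCOC)c4c(c3[C@H]2c2cc(OC)cc(OC)c2)C[C@H](c2ccc(OC)cc2OC)c2c(OC)cc(OC)cc2/C4=C\c2ccc(OC)cc2)cc1
A3 | alternative 3 | 3,4-fused 2-(4-methoxyphenyl)benzofuran containing the seven-membered ring, with furan 1 in place | COc1ccc([C@@H]2Oc3cc4c5c(c3[C@H]2c2cc(OC)cc(OC)c2)C[C@H](c2ccc(OC)cc2OC)c2c(OC)cc(OC)cc2-c5c(-c2ccc(OC)cc2)o4)cc1
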